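**Retrosynthetic overview**
1. Last C–O bond: the C8–O ester, made by Yamaguchi coupling of a 15-O-silyl dehydromelitensin with an acetonide-protected (R)-3,4-dihydroxy-2-methylenebutanoic acid, followed by one acid deprotection.
2. Key step, ring 3 (α-methylene-γ-lactone): the C12–O bonds are made from a C7 isopropenyl group and the C6 hydroxyl by a new one-flask allylic C–H hydroxylation/oxidative lactonization.
3. Ring 2 (cyclohexane): C6–C7 by carbonyl-ene closure of an open-chain aldehyde, which also creates the C6 hydroxyl.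
4. C10 and C5 are set on a temporary δ-lactone (ring 1, O8 tethered to C6) by vinyl conjugate addition and enolate alkenylation; the lactone is then opened.
5. Ring 1 comes from prenal and methyl 3-methylbut-3-enoate by a catalytic asymmetric vinylogous aldol–lactonization that sets C8. Ring order: δ-lactone (temporary), cyclohexane, γ-lactone.

Assumption: the target is taken exactly as drawn (elemane numbering C1–C15, side-chain carbinol C3′ R); in step 1 whichever DTBM-SEGPHOS antipode gives the 6S lactone is used.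

**Route**

Step 1
Reactants: 1 3-methylbut-2-enal (prenal); 2 methyl 3-methylbut-3-enoate
Product: 4 (6S)-4-methyl-6-(2-methylprop-1-en-1-yl)-5,6-dihydro-2H-pyran-2-one, via Z-hydroxy ester 3 (not isolated)
Conditions: Cu(MeCN)4PF6 (5 mol%), DTBM-SEGPHOS (6 mol%, enantiomer chosen for the 6S lactone), Et3N (10 mol%), THF, −20 °C
Reagents that add atoms: none
Why: Monovalent-copper/bisphosphine-catalysed direct asymmetric vinylogous aldol reaction: the copper dienolate of 2 attacks the aldehyde through its γ-carbon on the face chosen by the ligand (sets C8, the only catalyst-controlled stereocentre), and the Z-configured aldolate 3 closes onto the ester to give the δ-lactone.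

Step 2
Reactants: 4 (6S)-4-methyl-6-(2-methylprop-1-en-1-yl)-5,6-dihydro-2H-pyran-2-one
Product: 6 (4R,6S)-4-ethenyl-4-methyl-6-(2-methylprop-1-en-1-yl)oxan-2-one, via silyl ketene acetal 5 (not isolated)
Conditions: CH2=CHMgBr (2 equiv), CuBr·SMe2 (10 mol%), Me3SiCl (2 equiv), THF, −78 °C; aq. NH4Cl
Reagents that add atoms: vinylmagnesium bromide, C=C[Mg]Br
Why: Copper-catalysed conjugate addition of a vinyl Grignard reagent accelerated by Me3SiCl: axial attack on the half-chair anti to the pseudo-equatorial C6 alkenyl group builds the quaternary centre C10 with vinyl trans to the C8 side chain, and the allylic lactone C–O bond is not displaced at −78 °C.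

Step 3
Reactants: 7 2-bromoprop-2-en-1-ol
Product: 8 [(2-bromoprop-2-en-1-yl)oxy](tert-butyl)dimethylsilane
Conditions: t-BuMe2SiCl, imidazole, CH2Cl2, 0 °C to rt
Reagents that add atoms: tert-butyldimethylsilyl chloride, CC(C)(C)[Si](C)(C)Cl
Why: Imidazole-promoted silyl ether formation on a primary allylic alcohol; no stereocentre is involved.

Step 4
Reactants: 6 (4R,6S)-4-ethenyl-4-methyl-6-(2-methylprop-1-en-1-yl)oxan-2-one; 8 [(2-bromoprop-2-en-1-yl)oxy](tert-butyl)dimethylsilane
Product: 10 (3R,4S,6S)-3-(3-{[tert-butyl(dimethyl)silyl]oxy}prop-1-en-2-yl)-4-ethenyl-4-methyl-6-(2-methylprop-1-en-1-yl)oxan-2-one, via lithium enolate 9 (not isolated)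
Conditions: LiN(SiMe3)2 (1.05 equiv), toluene, −78 °C; then 8, Pd(dba)2 (5 mol%), P(t-Bu)3 (10 mol%), −78 °C to rt
Reagents that add atoms: none
Why: Palladium-catalysed α-alkenylation of an ester enolate with an alkenyl bromide (Buchwald–Hartwig-type enolate coupling): the alkenylpalladium bromide binds the enolate carbon on the face anti to the axial vinyl group and reductive elimination places the propenyl unit trans to vinyl (sets C5).

Step 5
Reactants: 10 the alkenylated lactone
Product: 11 (2R,3S,5S)-2-(3-{[tert-butyl(dimethyl)silyl]oxy}prop-1-en-2-yl)-3-ethenyl-5-hydroxy-N-methoxy-N,3,7-trimethyloct-6-enamide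
Conditions: MeNH(OMe)·HCl, AlMe3, CH2Cl2, 0 °C to rt; aq. potassium sodium tartrate
Reagents that add atoms: N,O-dimethylhydroxylamine hydrochloride, CNOC.Cl
Why: Weinreb aminolysis with the aluminium amide opens the temporary δ-lactone without touching a stereocentre and frees the C8 hydroxyl.

Step 6
Reactants: 11 the hydroxy Weinreb amide
Product: 12 (2R,3S,5S)-2-(3-{[tert-butyl(dimethyl)silyl]oxy}prop-1-en-2-yl)-3-ethenyl-N-methoxy-N,3,7-trimethyl-5-[(triethylsilyl)oxy]oct-6-enamide
Conditions: Et3SiOTf, 2,6-lutidine, CH2Cl2, −78 °C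
Reagents that add atoms: triethylsilyl trifluoromethanesulfonate, CC[Si](CC)(CC)OS(=O)(=O)C(F)(F)F
Why: Silyl triflate silylation caps the secondary allylic alcohol so that the aldehyde of step 7 cannot close to a lactol and so that only O6 can lactonize in step 9.

Step 7
Reactants: 12 the silylated Weinreb amide
Product: 13 (2R,3S,5S)-2-(3-{[tert-butyl(dimethyl)silyl]oxy}prop-1-en-2-yl)-3-ethenyl-3,7-dimethyl-5-[(triethylsilyl)oxy]oct-6-enal
Conditions: i-Bu2AlH, THF, −78 °C; aq. potassium sodium tartrate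
Reagents that add atoms: none
Why: Weinreb-amide reduction: the chelated aluminium hemiaminal is stable at −78 °C and releases the aldehyde on work-up without over-reduction or epimerization of C5.

Step 8
Reactants: 13 the aldehyde
Product: 14 (1R,2R,3S,5S,6S)-2-(3-{[tert-butyl(dimethyl)silyl]oxy}prop-1-en-2-yl)-3-ethenyl-3-methyl-6-(prop-1-en-2-yl)-5-[(triethylsilyl)oxy]cyclohexan-1-ol
Conditions: Me2AlCl (1.5 equiv), CH2Cl2, −78 to −40 °C
Reagents that add atoms: none
Why: Lewis-acid-promoted intramolecular carbonyl-ene reaction of the citronellal-to-isopulegol kind: the chair transition state with the C5 propenyl, C8 silyloxy and C10 vinyl groups equatorial (C10 methyl axial, which also disfavours an axial carbonyl oxygen) forms C6–C7 with hydroxyl and isopropenyl trans-diequatorial (sets C6 and C7).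

Step 9
Reactants: 14 the cyclohexanol
Product: 17 15-(tert-butyldimethylsilyloxy)-8α-(triethylsilyloxy)elema-1,3,11(13)-trien-12,6α-olide, via C12 allylic alcohol 15 (not isolated), via C12 lactol 16 (not isolated)
Conditions: SeO2 (20 mol%), t-BuOOH (2 equiv), CH2Cl2, 0 °C to rt; then TEMPO (20 mol%), PhI(OAc)2 (2.5 equiv), same flask, rt
Reagents that add atoms: selenium dioxide, O=[Se]=O (oxygen carrier); tert-butyl hydroperoxide, CC(C)(C)OO (terminal oxygen source)
Why: Proposed new method: a one-flask relay of tetravalent-selenium allylic C–H hydroxylation and oxoammonium oxidation, the closest known reaction types being SeO2/t-BuOOH allylic oxidation and nitroxyl-catalysed oxidative lactonization of 1,4-diols, which are so far run as separate steps; SeO2 attacks the most electron-rich alkene that has allylic hydrogens (the C7 isopropenyl group, since the silyloxymethyl alkene is inductively deactivated and the vinyl group has no allylic hydrogen) by ene reaction and [2,3]-shift to give the C12 alcohol 15, the oxoammonium salt oxidizes this primary allylic alcohol, the C6 hydroxyl traps the aldehyde as lactol 16 (C8 is silylated, so only the 6,12-ring can form) and a second oxidation gives the α-methylene lactone, with any over-oxidized enal from the first stage funnelling to the same product and no stereocentre changed.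

Step 10
Reactants: 17 the bis-silyl lactone
Product: 18 15-(tert-butyldimethylsilyloxy)-8α-hydroxyelema-1,3,11(13)-trien-12,6α-olide (15-O-TBS-dehydromelitensin)
Conditions: PPTS (20 mol%), MeOH/CH2Cl2 (1:4), 0 °C
Reagents that add atoms: none
Why: Acid-catalysed methanolysis removes the secondary triethylsilyl ether much faster than the primary tert-butyldimethylsilyl ether (selective desilylation), exposing only the C8 hydroxyl.

Step 11
Reactants: 19 methyl (4S)-2,2-dimethyl-1,3-dioxolane-4-carboxylate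
Product: 21 (4R)-4-ethynyl-2,2-dimethyl-1,3-dioxolane, via (4S)-2,2-dimethyl-1,3-dioxolane-4-carbaldehyde 20 (not isolated)
Conditions: i-Bu2AlH, CH2Cl2, −78 °C; then MeOH, K2CO3, dimethyl (1-diazo-2-oxopropyl)phosphonate, 0 °C to rt
Reagents that add atoms: dimethyl (1-diazo-2-oxopropyl)phosphonate, CC(=O)C(=[N+]=[N-])P(=O)(OC)OC
Why: Partial ester reduction followed in the same flask by Ohira–Bestmann (Seyferth–Gilbert) homologation, which converts the α-alkoxy aldehyde faster than it epimerizes (the descriptor changes from S to R only because the priorities change).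

Step 12
Reactants: 21 (4R)-4-ethynyl-2,2-dimethyl-1,3-dioxolane
Product: 22 2-[(4R)-2,2-dimethyl-1,3-dioxolan-4-yl]prop-2-enoic acid
Conditions: Pd(OAc)2 (2 mol%), Xantphos (4 mol%), HCO2H (2 equiv), Ac2O (20 mol%), toluene, 80 °C
Reagents that add atoms: formic acid, OC=O
Why: Palladium-hydride-catalysed Markovnikov hydrocarboxylation of a terminal alkyne with formic acid as the CO/water surrogate gives the 2-substituted acrylic acid without involving the stereocentre.

Step 13
Reactants: 18 15-O-TBS-dehydromelitensin; 22 the acetonide acid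
Product: 24 15-(tert-butyldimethylsilyloxy)-8α-{2-[(4R)-2,2-dimethyl-1,3-dioxolan-4-yl]prop-2-enoyloxy}elema-1,3,11(13)-trien-12,6α-olide, via mixed anhydride 23 (not isolated)
Conditions: 2,4,6-Cl3C6H2COCl, Et3N, toluene, rt; then 18, DMAP, rt
Reagents that add atoms: none
Why: Yamaguchi esterification: the mixed anhydride acylates the only free hydroxyl (equatorial C8–OH) under DMAP catalysis, forming the C8–O ester bond that joins the two fragments with retention at C8 and C3′.

Step 14
Reactants: 24 the protected ester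
Product: 25 8α-[(3R)-3,4-dihydroxy-2-methylidenebutanoyloxy]-15-hydroxyelema-1,3,11(13)-trien-12,6α-olide (CNP0234188.1)
Conditions: TFA/H2O/THF (1:1:4), 0 °C to rt
Reagents that add atoms: none
Why: Aqueous acid hydrolysis removes the terminal acetonide and the primary allylic silyl ether in one operation, while the α-methylene lactone and the acrylate ester are stable to mild acid.

**Compound list**
1 | 3-methylbut-2-enal (prenal) | CC(C)=CC=O | starting material
2 | methyl 3-methylbut-3-enoate | C=C(C)CC(=O)OC | starting material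
3 | methyl (2Z,5S)-5-hydroxy-3,7-dimethylocta-2,6-dienoate (formed as its copper alkoxide) | COC(=O)/C=C(\C[C@H](O)C=C(C)C)C | intermediate
4 | (6S)-4-methyl-6-(2-methylprop-1-en-1-yl)-5,6-dihydro-2H-pyran-2-one | CC(C)=C[C@@H]1CC(C)=CC(=O)O1 | intermediate
5 | (2S,4S)-4-ethenyl-4-methyl-2-(2-methylprop-1-en-1-yl)-6-[(trimethylsilyl)oxy]-3,4-dihydro-2H-pyran | C=C[C@]1(C)C[C@@H](C=C(C)C)OC(O[Si](C)(C)C)=C1 | intermediate
6 | (4R,6S)-4-ethenyl-4-methyl-6-(2-methylprop-1-en-1-yl)oxan-2-one | C=C[C@]1(C)C[C@@H](C=C(C)C)OC(=O)C1 | intermediate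
7 | 2-bromoprop-2-en-1-ol | C=C(Br)CO | starting material
8 | [(2-bromoprop-2-en-1-yl)oxy](tert-butyl)dimethylsilane | C=C(Br)CO[Si](C)(C)C(C)(C)C | intermediate
9 | lithium enolate of 6 | C=C[C@]1(C)C[C@@H](C=C(C)C)OC(O[Li])=C1 | intermediate
10 | (3R,4S,6S)-3-(3-{[tert-butyl(dimethyl)silyl]oxy}prop-1-en-2-yl)-4-ethenyl-4-methyl-6-(2-methylprop-1-en-1-yl)oxan-2-one | C=C[C@]1(C)C[C@@H](C=C(C)C)OC(=O)[C@H]1C(=C)CO[Si](C)(C)C(C)(C)C | intermediate
11 | (2R,3S,5S)-2-(3-{[tert-butyl(dimethyl)silyl]oxy}prop-1-en-2-yl)-3-ethenyl-5-hydroxy-N-methoxy-N,3,7-trimethyloct-6-enamide | C=C[C@](C)(C[C@H](O)C=C(C)C)[C@H](C(=C)CO[Si](C)(C)C(C)(C)C)C(=O)N(C)OC | intermediate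
12 | (2R,3S,5S)-2-(3-{[tert-butyl(dimethyl)silyl]oxy}prop-1-en-2-yl)-3-ethenyl-N-methoxy-N,3,7-trimethyl-5-[(triethylsilyl)oxy]oct-6-enamide | C=C[C@](C)(C[C@H](O[Si](CC)(CC)CC)C=C(C)C)[C@H](C(=C)CO[Si](C)(C)C(C)(C)C)C(=O)N(C)OC | intermediate
13 | (2R,3S,5S)-2-(3-{[tert-butyl(dimethyl)silyl]oxy}prop-1-en-2-yl)-3-ethenyl-3,7-dimethyl-5-[(triethylsilyl)oxy]oct-6-enal | C=C[C@](C)(C[C@H](O[Si](CC)(CC)CC)C=C(C)C)[C@H](C(=C)CO[Si](C)(C)C(C)(C)C)C=O | intermediate
14 | (1R,2R,3S,5S,6S)-2-(3-{[tert-butyl(dimethyl)silyl]oxy}prop-1-en-2-yl)-3-ethenyl-3-methyl-6-(prop-1-en-2-yl)-5-[(triethylsilyl)oxy]cyclohexan-1-ol (15-silyloxy-8α-silyloxyelema-1,3,11-trien-6α-ol) | C=C[C@]1(C)C[C@H](O[Si](CC)(CC)CC)[C@@H](C(C)=C)[C@H](O)[C@H]1C(=C)CO[Si](C)(C)C(C)(C)C | intermediate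
15 | 15-(tert-butyldimethylsilyloxy)-8α-(triethylsilyloxy)elema-1,3,11(13)-triene-6α,12-diol | C=C[C@]1(C)C[C@H](O[Si](CC)(CC)CC)[C@@H](C(=C)CO)[C@H](O)[C@H]1C(=C)CO[Si](C)(C)C(C)(C)C | intermediate
16 | 15-(tert-butyldimethylsilyloxy)-6α,12-epoxy-8α-(triethylsilyloxy)elema-1,3,11(13)-trien-12-ol (lactol, C12 epimers) | C=C[C@]1(C)C[C@H](O[Si](CC)(CC)CC)[C@H]2C(=C)C(O)O[C@@H]2[C@H]1C(=C)CO[Si](C)(C)C(C)(C)C | intermediate
17 | 15-(tert-butyldimethylsilyloxy)-8α-(triethylsilyloxy)elema-1,3,11(13)-trien-12,6α-olide | C=C[C@]1(C)C[C@H](O[Si](CC)(CC)CC)[C@H]2C(=C)C(=O)O[C@@H]2[C@H]1C(=C)CO[Si](C)(C)C(C)(C)C | intermediate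
18 | 15-(tert-butyldimethylsilyloxy)-8α-hydroxyelema-1,3,11(13)-trien-12,6α-olide | C=C[C@]1(C)C[C@H](O)[C@H]2C(=C)C(=O)O[C@@H]2[C@H]1C(=C)CO[Si](C)(C)C(C)(C)C | intermediate
19 | methyl (4S)-2,2-dimethyl-1,3-dioxolane-4-carboxylate | COC(=O)[C@@H]1COC(C)(C)O1 | starting material
20 | (4S)-2,2-dimethyl-1,3-dioxolane-4-carbaldehyde | O=C[C@@H]1COC(C)(C)O1 | intermediate
21 | (4R)-4-ethynyl-2,2-dimethyl-1,3-dioxolane | C#C[C@@H]1COC(C)(C)O1 | intermediate
22 | 2-[(4R)-2,2-dimethyl-1,3-dioxolan-4-yl]prop-2-enoic acid | OC(=O)C(=C)[C@@H]1COC(C)(C)O1 | intermediate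
23 | 2-[(4R)-2,2-dimethyl-1,3-dioxolan-4-yl]prop-2-enoic 2,4,6-trichlorobenzoic anhydride | C=C(C(=O)OC(=O)c1c(Cl)cc(Cl)cc1Cl)[C@@H]1COC(C)(C)O1 | intermediate
24 | 15-(tert-butyldimethylsilyloxy)-8α-{2-[(4R)-2,2-dimethyl-1,3-dioxolan-4-yl]prop-2-enoyloxy}elema-1,3,11(13)-trien-12,6α-olide | C=C[C@]1(C)C[C@H](OC(=O)C(=C)[C@@H]3COC(C)(C)O3)[C@H]2C(=C)C(=O)O[C@@H]2[C@H]1C(=C)CO[Si](C)(C)C(C)(C)C | intermediate
25 | 8α-[(3R)-3,4-dihydroxy-2-methylidenebutanoyloxy]-15-hydroxyelema-1,3,11(13)-trien-12,6α-olide (CNP0234188.1) | C=C[C@]1(C)C[C@H](OC(=O)C(=C)[C@@H](O)CO)[C@H]2C(=C)C(=O)O[C@@H]2[C@H]1C(=C)CO | target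

**Step count and risks**
Total step count: 14. Longest linear sequence: 11 (steps 1, 2, 4 to 10, 13, 14); steps 3, 11 and 12 make the two side fragments.

The three steps most likely to fail:

Step 4 (enolate alkenylation next to the quaternary centre). The risks are slow coupling at the hindered α-carbon, ionization of the allylic lactone C–O bond by zerovalent palladium, and epimerization of C5. The fallback is an aldol–Peterson sequence that sets out from 6. Enolate 9 (LiN(SiMe3)2, THF, −78 °C) is added to 1-{[tert-butyl(dimethyl)silyl]oxy}-3-(trimethylsilyl)propan-2-one F1, which is made from ethyl {[tert-butyl(dimethyl)silyl]oxy}acetate and Me3SiCH2Li. The ketone is attacked anti to the axial vinyl group, giving the β-hydroxysilane aldol adduct F2. KH in THF then effects Peterson elimination, which can only form the terminal methylene, and the route is rejoined at 10.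

Step 8 (carbonyl-ene ring closure). The risks are a sluggish reaction of the α-branched aldehyde and ionization next to the allylic silyl ether. The fallback is a Nozaki–Hiyama allylation that sets out from 12. Ene-type chlorination of the trisubstituted alkene (Ca(OCl)2, CO2, CH2Cl2/H2O, 0 °C) gives the allylic chloride amide F3. Reduction with i-Bu2AlH at −78 °C gives the chloro aldehyde F4. CrCl2 in THF then forms the allylchromium species, which adds to the aldehyde through its more substituted carbon in a chair transition state, and the route is rejoined at 14.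

Step 9 (the new relay lactonization). The risks are incompatibility of the two oxidation systems in one flask, oxidation of the silyloxymethyl alkene, and oxidation of the C6 hydroxyl before the lactol forms. The fallback uses known chemistry and sets out from 14. SeO2 (0.5 equiv)/t-BuOOH in CH2Cl2 at 0 °C gives the allylic diol 15, which is isolated. Activated MnO2 in CH2Cl2 then oxidizes only the allylic primary alcohol and the derived lactol 16, and the route is rejoined at 17. This stepwise sequence makes no compound outside the list (F0).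

**Further compounds**
F1 | step 4 | 1-{[tert-butyl(dimethyl)silyl]oxy}-3-(trimethylsilyl)propan-2-one | C[Si](C)(C)CC(=O)CO[Si](C)(C)C(C)(C)C
F2 | step 4 | 3-[1-{[tert-butyl(dimethyl)silyl]oxy}-2-hydroxy-3-(trimethylsilyl)propan-2-yl]-4-ethenyl-4-methyl-6-(2-methylprop-1-en-1-yl)oxan-2-one (ring configuration as in 10, carbinol centre as formed) | C=C[C@]1(C)C[C@@H](C=C(C)C)OC(=O)[C@H]1C(O)(C[Si](C)(C)C)CO[Si](C)(C)C(C)(C)C
F3 | step 8 | (2R,3S,5S)-2-(3-{[tert-butyl(dimethyl)silyl]oxy}prop-1-en-2-yl)-6-chloro-3-ethenyl-N-methoxy-N,3,7-trimethyl-5-[(triethylsilyl)oxy]oct-7-enamide (C6 epimers) | C=C[C@](C)(C[C@H](O[Si](CC)(CC)CC)C(Cl)C(C)=C)[C@H](C(=C)CO[Si](C)(C)C(C)(C)C)C(=O)N(C)OC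
F4 | step 8 | (2R,3S,5S)-2-(3-{[tert-butyl(dimethyl)silyl]oxy}prop-1-en-2-yl)-6-chloro-3-ethenyl-3,7-dimethyl-5-[(triethylsilyl)oxy]oct-7-enal (C6 epimers) | C=C[C@](C)(C[C@H](O[Si](CC)(CC)CC)C(Cl)C(C)=C)[C@H](C(=C)CO[Si](C)(C)C(C)(C)C)C=O
F0 | step 9 | none | none
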